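The disconnection on which everything rests is the aryl ketone bond between carbonyl carbon C1 and C1′ of the resorcinol ring. The key step exploits two features. First, C1′ and the prenylated C5′ are the equivalent 4,6-positions of resorcinol, so 4,6-dibromoresorcinol delivers both by successive Br/Li exchanges. Second, the vicinal C1 carbonyl/C2 hydroxyl pair can be tied into a 1,3-dioxolan-4-one ring made from O-methyl-L-tyrosine, which already holds (S)-C2. Addition of the 5-prenylated 2,4-bis(MOM-oxy)phenyllithium to this lactone forms C1–C1′ and halts at a chelated hemiketal alkoxide. On cold acidic quench the alkoxide sheds acetone, so ketone and free carbinol appear in one operation.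

Key step: step 5

Remark on the chemistry: C1 = ketone carbon, C2 = carbinol carbon, C3 = benzylic CH2. Primed numbers belong to the resorcinol ring (C1′ acylated, O-2′ and O-4′ hydroxyl oxygens, C5′ prenylated). C2 reads as (S), the spatial arrangement of the L-amino acids.

Step 1
Reactants: 1 O-methyl-L-tyrosine
Product: 4 (S)-2-hydroxy-3-(4-methoxyphenyl)propanoic acid, via diazonium carboxylate 2 (not isolated), via alpha-lactone 3 (not isolated)
Conditions: NaNO2, 1 M aq H2SO4, 0 °C → rt
Reagents that add atoms: water, O
Why: Diazotization of an α-amino acid should run with net retention, because the carboxylate of 2 displaces N2 with inversion to give α-lactone 3 and water opens 3 at the same carbon with a second inversion, so C2 stays (S).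

Step 2
Reactants: 4 (S)-2-hydroxy-3-(4-methoxyphenyl)propanoic acid
Product: 5 (S)-5-(4-methoxybenzyl)-2,2-dimethyl-1,3-dioxolan-4-one
Conditions: Me2C(OMe)2, p-TsOH·H2O (cat.), CH2Cl2, rt
Reagents that add atoms: 2,2-dimethoxypropane, COC(C)(C)OC
Why: Acid-catalysed transketalization (acetonide formation) of the α-hydroxy acid closes the five-membered lactone without breaking any bond at C2, and it protects the hydroxyl and activates the carboxyl at the same time.

Step 3
Reactants: 6 4,6-dibromoresorcinol
Product: 7 1,5-dibromo-2,4-bis(methoxymethoxy)benzene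
Conditions: MOMCl, i-Pr2NEt, CH2Cl2, 0 °C → rt
Reagents that add atoms: chloromethyl methyl ether (MOMCl), COCCl
Why: Williamson-type O-alkylation of both acidic phenols should give formaldehyde acetals that withstand organolithium reagents and later coordinate lithium.

Step 4
Reactants: 7 1,5-dibromo-2,4-bis(methoxymethoxy)benzene; 8 prenyl bromide
Product: 11 1-bromo-2,4-bis(methoxymethoxy)-5-(3-methylbut-2-en-1-yl)benzene, via monolithio arene 9 (not isolated), via arylcopper 10 (not isolated)
Conditions: n-BuLi (1.0 equiv), THF, −78 °C; CuBr·SMe2 (1.0 equiv), −78 → −40 °C; 8, −40 → 0 °C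
Reagents that add atoms: none
Why: Halogen–metal exchange with one equivalent of n-BuLi should stop at 9 because a second exchange would build a dianion, the two bromines are homotopic so only one mono-product exists, and transmetalation to 10 steers the copper-mediated allylic substitution to the unhindered CH2 terminus of 8 (SN2).

Step 5
Reactants: 11 1-bromo-2,4-bis(methoxymethoxy)-5-(3-methylbut-2-en-1-yl)benzene; 5 (S)-5-(4-methoxybenzyl)-2,2-dimethyl-1,3-dioxolan-4-one
Product: 14 (S)-1-[2,4-bis(methoxymethoxy)-5-(3-methylbut-2-en-1-yl)phenyl]-2-hydroxy-3-(4-methoxyphenyl)propan-1-one, via aryllithium 12 (not isolated), via lithium hemiketal alkoxide 13 (not isolated)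
Conditions: 11, n-BuLi (1.0 equiv), THF, −78 °C; 5 in THF, −78 °C; AcOH, −78 °C → rt
Reagents that add atoms: none
Why: Bromine–lithium exchange converts 11 into aryllithium 12 with the carbanion exactly at C1′, and 12 adds to the lactone carbonyl C1 of 5 to give the tetrahedral lithium hemiketal alkoxide 13. At −78 °C 13 is held together by its five-membered ring and by coordination of lithium to the ortho MOM oxygen, so no ketone is exposed while 12 is still present; protonation with AcOH and warming then open the ring and expel acetone, which releases the aryl ketone and the free C2 hydroxyl in the same operation. The closest known reaction type is the mono-addition of aryllithium reagents to lactones and to 1,3-dioxolan-4-ones of α-hydroxy acids (nucleophilic acyl substitution through a stable tetrahedral adduct, the lactone counterpart of the Weinreb ketone synthesis). No ring is closed, since the temporary dioxolanone ring is only opened. No lasting stereocentre is formed, because the hemiketal carbon of 13 (either configuration) ends as the planar carbonyl, and C2 stays (S) because none of its bonds is broken and the enolizable ketone first appears under cold, acidic conditions. The step needs site selectivity on the ring, which the position of the bromine in 11 secures against the otherwise more acidic C3′–H between the two acetal oxygens, and addition rather than α-deprotonation of 5, which the strongly electrophilic acylal-type carbonyl and the low temperature secure, while any enolate that does form returns lactone and not ketone and so cannot lower the optical purity of 14.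

Step 6
Reactants: 14 (S)-1-[2,4-bis(methoxymethoxy)-5-(3-methylbut-2-en-1-yl)phenyl]-2-hydroxy-3-(4-methoxyphenyl)propan-1-one
Product: 15 lespeflorin C2
Conditions: HCl (1 M in MeOH), 0 °C → rt
Reagents that add atoms: none
Why: Acid-catalysed transacetalization (MOM cleavage) should pass both CH2OMe groups to methanol as dimethoxymethane, while the dilute acid and low temperature leave the prenyl alkene, the aryl methyl ether and the (S)-α-hydroxy ketone untouched.

Compound list
1 | O-methyl-L-tyrosine [(S)-2-amino-3-(4-methoxyphenyl)propanoic acid] | COc1ccc(C[C@H](N)C(=O)O)cc1 | starting material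
2 | (S)-1-carboxylato-2-(4-methoxyphenyl)ethanediazonium (diazonium carboxylate) | COc1ccc(C[C@H]([N+]#N)C(=O)[O-])cc1 | intermediate
3 | (R)-3-(4-methoxybenzyl)oxiran-2-one (α-lactone) | COc1ccc(C[C@@H]2C(=O)O2)cc1 | intermediate
4 | (S)-2-hydroxy-3-(4-methoxyphenyl)propanoic acid | COc1ccc(C[C@H](O)C(=O)O)cc1 | intermediate
5 | (S)-5-(4-methoxybenzyl)-2,2-dimethyl-1,3-dioxolan-4-one | COc1ccc(C[C@H]2C(=O)OC(C)(C)O2)cc1 | intermediate
6 | 4,6-dibromoresorcinol (4,6-dibromobenzene-1,3-diol) | Oc1cc(O)c(Br)cc1Br | starting material
7 | 1,5-dibromo-2,4-bis(methoxymethoxy)benzene | COCOc1cc(OCOC)c(Br)cc1Br | intermediate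
8 | prenyl bromide (1-bromo-3-methylbut-2-ene) | CC(C)=CCBr | starting material
9 | [5-bromo-2,4-bis(methoxymethoxy)phenyl]lithium | COCOc1cc(OCOC)c(Br)cc1[Li] | intermediate
10 | [5-bromo-2,4-bis(methoxymethoxy)phenyl]copper | COCOc1cc(OCOC)c(Br)cc1[Cu] | intermediate
11 | 1-bromo-2,4-bis(methoxymethoxy)-5-(3-methylbut-2-en-1-yl)benzene | COCOc1cc(OCOC)c(CC=C(C)C)cc1Br | intermediate
12 | [2,4-bis(methoxymethoxy)-5-(3-methylbut-2-en-1-yl)phenyl]lithium | COCOc1cc(OCOC)c(CC=C(C)C)cc1[Li] | intermediate
13 | lithium (5S)-4-[2,4-bis(methoxymethoxy)-5-(3-methylbut-2-en-1-yl)phenyl]-5-(4-methoxybenzyl)-2,2-dimethyl-1,3-dioxolan-4-olate (C4 undefined) | COc1ccc(C[C@H]2C(O[Li])(c3cc(CC=C(C)C)c(OCOC)cc3OCOC)OC(C)(C)O2)cc1 | intermediate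
14 | (S)-1-[2,4-bis(methoxymethoxy)-5-(3-methylbut-2-en-1-yl)phenyl]-2-hydroxy-3-(4-methoxyphenyl)propan-1-one | COc1ccc(C[C@H](O)C(=O)c2cc(CC=C(C)C)c(OCOC)cc2OCOC)cc1 | intermediate
15 | lespeflorin C2 [(S)-1-[2,4-dihydroxy-5-(3-methylbut-2-en-1-yl)phenyl]-2-hydroxy-3-(4-methoxyphenyl)propan-1-one] | COc1ccc(C[C@H](O)C(=O)c2cc(CC=C(C)C)c(O)cc2O)cc1 | target

Total step count: 6.
Longest linear sequence: 4 steps (6 → 7 → 11 → 14 → 15). The branch 1 → 4 → 5 → 14 → 15 is equally long.

Steps most likely to fail

Step 5. The basic aryllithium may deprotonate the lactone at C2 instead of adding. The tetrahedral adduct may also collapse early, so that a second aryl group adds. The fallback sets out from 11 (and uses 5) and comes back at 14; it replaces the polar addition by a base-free Pd/Cu-mediated Liebeskind–Srogl ketone synthesis. Aryllithium 12, made from 11 as before, is trapped with B(OiPr)3 and hydrolysed with aqueous NH4Cl to [2,4-bis(methoxymethoxy)-5-(3-methylbut-2-en-1-yl)phenyl]boronic acid F1. Lactone 5 is opened with Me2AlSEt (AlMe3, EtSH, CH2Cl2, 0 °C) to S-ethyl (S)-2-hydroxy-3-(4-methoxyphenyl)propanethioate F2. Coupling of the two with Pd2(dba)3, P(OEt)3 and copper(I) thiophene-2-carboxylate in THF at rt to 50 °C, a reaction type that preserves α-stereocentres of thioesters, should give 14.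

Step 6. While the slower 4′-O-MOM group is being cleaved, the freed 4′-phenol may close onto the protonated prenyl alkene, or HCl/MeOH may add across that alkene. The fallback sets out from 7 and comes back at 15; it installs the acid-sensitive trisubstituted alkene only after the acid step.
- Arylcopper 10, made from 7 through 9 as in step 4, is allylated with allyl bromide to 1-allyl-5-bromo-2,4-bis(methoxymethoxy)benzene F3.
- Br/Li exchange gives [5-allyl-2,4-bis(methoxymethoxy)phenyl]lithium F4.
- This adds to 5 to give the allyl-series lithium hemiketal alkoxide F5 and, after the AcOH quench, (S)-1-[5-allyl-2,4-bis(methoxymethoxy)phenyl]-2-hydroxy-3-(4-methoxyphenyl)propan-1-one F6.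
- HCl/MeOH then gives (S)-1-(5-allyl-2,4-dihydroxyphenyl)-2-hydroxy-3-(4-methoxyphenyl)propan-1-one F7, whose monosubstituted alkene is much harder to protonate.
- Olefin cross-metathesis with 2-methylbut-2-ene (second-generation NHC ruthenium benzylidene catalyst, CH2Cl2, 40 °C) converts allyl into prenyl and gives 15.

Step 4. Proton transfer or a second exchange may blur the desymmetrization. The allylic substitution may also leak to the tertiary terminus (SN2′) or to homocoupling. The fallback sets out from 7 and comes back at 11. It is a Stille cross-coupling of 7 with one equivalent of tributyl(3-methylbut-2-en-1-yl)stannane (Pd(PPh3)4, DMF, 90 °C). The first coupling makes the ring more electron-rich and more hindered, which slows a second oxidative addition. No new compound arises on this way (F0).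

Further compounds
F1 | step 5 | [2,4-bis(methoxymethoxy)-5-(3-methylbut-2-en-1-yl)phenyl]boronic acid | COCOc1cc(OCOC)c(CC=C(C)C)cc1B(O)O
F2 | step 5 | S-ethyl (S)-2-hydroxy-3-(4-methoxyphenyl)propanethioate | COc1ccc(C[C@H](O)C(=O)SCC)cc1
F3 | step 6 | 1-allyl-5-bromo-2,4-bis(methoxymethoxy)benzene | COCOc1cc(OCOC)c(CC=C)cc1Br
F4 | step 6 | [5-allyl-2,4-bis(methoxymethoxy)phenyl]lithium | COCOc1cc(OCOC)c(CC=C)cc1[Li]
F5 | step 6 | lithium (5S)-4-[5-allyl-2,4-bis(methoxymethoxy)phenyl]-5-(4-methoxybenzyl)-2,2-dimethyl-1,3-dioxolan-4-olate (C4 undefined) | COc1ccc(C[C@H]2C(O[Li])(c3cc(CC=C)c(OCOC)cc3OCOC)OC(C)(C)O2)cc1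
F6 | step 6 | (S)-1-[5-allyl-2,4-bis(methoxymethoxy)phenyl]-2-hydroxy-3-(4-methoxyphenyl)propan-1-one | COc1ccc(C[C@H](O)C(=O)c2cc(CC=C)c(OCOC)cc2OCOC)cc1
F7 | step 6 | (S)-1-(5-allyl-2,4-dihydroxyphenyl)-2-hydroxy-3-(4-methoxyphenyl)propan-1-one | COc1ccc(C[C@H](O)C(=O)c2cc(CC=C)c(O)cc2O)cc1
F0 | step 4 | none | none
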